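**Plan**

- Retrosynthesis (chroman ring C = O1, C2, C3, C4; B-ring carbons primed): the O–Si bonds on O7 and O4' are cut first, then the C3–C1' bond, which leaves two chromenes: 2H-chromene 5 (rings A/C) and 8-iodochromene 11 (ring B with its dimethylpyran). Compound 5 is cut at O1–C2 and C3=C4 back to salicylaldehyde 3; compound 11 is cut at O–CMe2 and at the ring–vinyl bond back to iodophenol 7.
- Enabling feature: C3 and C4 of ring C can be carried as the C3=C4 cis-styrene bond of a 2H-chromene. An aryl–Pd adds across it with the aryl on C3 and Pd on benzylic C4; the only β-hydrogen (on C3) is anti to Pd and C4a is aromatic, so the Pd–C4 bond waits until a hydride replaces it.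
- Forward order: ring C is closed on the A ring (Schweizer reaction); the dimethylpyran is closed on the B ring (propargyl Claisen cascade onto C3', the only free carbon ortho to the 2'-oxygen); the two halves are joined by reductive Heck hydroarylation; both silyl groups are then removed.
- Stereochemistry: the single stereocentre C3 (R) is set in the joining step by the chiral ligand on palladium during enantioface-selective arylpalladation; no later step can epimerise it.
- Helpers: the C3=C4 unsaturation (consumed by hydride in the joining step), iodine on C1' (lost in the same step) and the TIPS ethers on O7 and O4' (removed in step 8).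

Key step: step 7

Step 1
Reactants: 1 2,4,6-trihydroxybenzaldehyde
Product: 2 2,6-dihydroxy-4-[(triisopropylsilyl)oxy]benzaldehyde
Conditions: TIPSCl (1.05 equiv), imidazole (2.2 equiv), DMF, 0 °C
Reagents that add atoms: triisopropylsilyl chloride, CC(C)[Si](Cl)(C(C)C)C(C)C
Why: Regioselective O-silylation, since the 4-OH is the most acidic hydroxyl and the only one not flanked by the formyl group, so the bulky silyl chloride should react there first.

Step 2
Reactants: 2 2,6-dihydroxy-4-[(triisopropylsilyl)oxy]benzaldehyde
Product: 3 2-hydroxy-6-methoxy-4-[(triisopropylsilyl)oxy]benzaldehyde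
Conditions: MeI (1.05 equiv), K2CO3 (1.1 equiv), acetone, rt
Reagents that add atoms: iodomethane, CI
Why: Williamson O-methylation of one of two equivalent hydroxyls; after the first methylation the remaining hydroxyl is held in a strong hydrogen bond to the carbonyl and should react much more slowly, so one equivalent of MeI should stop at the monomethyl ether.

Step 3
Reactants: 3 2-hydroxy-6-methoxy-4-[(triisopropylsilyl)oxy]benzaldehyde
Product: 5 5-methoxy-7-[(triisopropylsilyl)oxy]-2H-chromene, via phosphonium ylide 4 (not isolated)
Conditions: NaH (1.05 equiv), THF, 0 °C; then CH2=CHPPh3Br (1.2 equiv), DMF, 60 °C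
Reagents that add atoms: vinyltriphenylphosphonium bromide, C=C[P+](c1ccccc1)(c1ccccc1)c1ccccc1.[Br-]
Why: Schweizer 2H-chromene synthesis, in which oxa-Michael addition of the phenoxide to the vinylphosphonium salt gives ylide 4 and intramolecular Wittig olefination of the neighbouring formyl group closes ring C.

Step 4
Reactants: 6 4-iodoresorcinol (4-iodobenzene-1,3-diol)
Product: 7 2-iodo-5-[(triisopropylsilyl)oxy]phenol
Conditions: TIPSCl (1.0 equiv), imidazole (2.0 equiv), CH2Cl2, −20 to 0 °C
Reagents that add atoms: triisopropylsilyl chloride, CC(C)[Si](Cl)(C(C)C)C(C)C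
Why: Regioselective O-silylation, since the hydroxyl para to iodine is unhindered while the one ortho to iodine is shielded by the halogen and less nucleophilic, so the bulky silyl chloride should discriminate; any regioisomer or bis-silyl ether would be removed by chromatography.

Step 5
Reactants: 7 2-iodo-5-[(triisopropylsilyl)oxy]phenol
Product: 8 {4-iodo-3-[(2-methylbut-3-yn-2-yl)oxy]phenoxy}triisopropylsilane
Conditions: 3-chloro-3-methylbut-1-yne (1.5 equiv), DBU (1.6 equiv), CuCl2·2H2O (1 mol %), MeCN, 0 °C
Reagents that add atoms: 3-chloro-3-methylbut-1-yne, CC(C)(Cl)C#C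
Why: Copper-catalysed propargylic etherification through a copper allenylidene-type electrophile, which should form the tertiary aryl propargyl ether of a hindered phenol at 0 °C without touching the aryl iodide.

Step 6
Reactants: 8 {4-iodo-3-[(2-methylbut-3-yn-2-yl)oxy]phenoxy}triisopropylsilane
Product: 11 8-iodo-2,2-dimethyl-5-[(triisopropylsilyl)oxy]-2H-chromene, via allenylphenol 9 (not isolated), via ortho-quinone methide 10 (not isolated)
Conditions: PhNEt2, 160 °C
Reagents that add atoms: none
Why: Aromatic propargyl Claisen rearrangement to the only free ortho carbon followed by enolisation to allenylphenol 9, 1,5-hydrogen shift to ortho-quinone methide 10 and oxa-6π electrocyclisation, which should close the 2,2-dimethylpyran with a single regiochemistry.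

Step 7
Reactants: 5 5-methoxy-7-[(triisopropylsilyl)oxy]-2H-chromene, 11 8-iodo-2,2-dimethyl-5-[(triisopropylsilyl)oxy]-2H-chromene
Product: 12 (3R)-3-{2,2-dimethyl-5-[(triisopropylsilyl)oxy]-2H-chromen-8-yl}-5-methoxy-7-[(triisopropylsilyl)oxy]chromane
Conditions: 5 (1.5 equiv), Pd2(dba)3 (2.5 mol %), (S)-t-Bu-PHOX (6 mol %; antipode chosen as explained under Why), HCO2Na (2 equiv), DMF, 60 °C
Reagents that add atoms: none
Why: Proposed new method: oxidative addition of Pd(0)·L* into the C–I bond of 11, iodide/formate exchange and syn arylpalladation of the C3=C4 bond of 5 should place the aryl group on C3 and palladium on benzylic C4 as an η3-benzyl species that cannot β-eliminate (C3–H is anti, C4a is aromatic), so that decarboxylation of the formate and C4–H reductive elimination release 12 and Pd(0). The closest known reaction types are the Pd-catalysed oxyarylation of 2H-chromenes with o-iodophenols, which shows the same carbopalladation (aryl to C3, Pd to C4) with the Pd–C4 bond taken by oxygen instead of hydride, and the enantioselective Pd/formate reductive Heck hydroarylation of norbornenes; the enantioselective intermolecular hydroarylation of a 2H-chromene is the untested part. No ring is closed in this step. The new stereocentre C3 is fixed at the migratory insertion, where the chiral P,N ligand on palladium selects one face of the planar chromene; which ligand antipode leads to 3R has to be found in a test run, and both antipodes are available. Regioselectivity (aryl to C3, not C4) should follow from η3-benzyl stabilisation by the electron-rich A ring and from the 5-methoxy group that shields C4, and chemoselectivity for the alkene of 5 over the chromene alkene of 11 and 12 should follow from the gem-dimethyl carbon that blocks carbopalladation there and from the excess of 5. Reduction of the aryl–Pd species before insertion should be held back by the sparingly soluble formate, which keeps the hydride supply low.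

Step 8
Reactants: 12 (3R)-3-{2,2-dimethyl-5-[(triisopropylsilyl)oxy]-2H-chromen-8-yl}-5-methoxy-7-[(triisopropylsilyl)oxy]chromane
Product: 13 (3R)-3-(5-hydroxy-2,2-dimethyl-2H-chromen-8-yl)-5-methoxychroman-7-ol
Conditions: TBAF (2.5 equiv), THF, 0 °C; AcOH quench
Reagents that add atoms: none
Why: Fluoride-mediated desilylation of both aryl silyl ethers under conditions that leave the chromene double bond, the methyl ether and the non-epimerisable C3 stereocentre untouched.

**Compound list**

1 | 2,4,6-trihydroxybenzaldehyde | O=Cc1c(O)cc(O)cc1O | starting material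
2 | 2,6-dihydroxy-4-[(triisopropylsilyl)oxy]benzaldehyde | O=Cc1c(O)cc(O[Si](C(C)C)(C(C)C)C(C)C)cc1O | intermediate
3 | 2-hydroxy-6-methoxy-4-[(triisopropylsilyl)oxy]benzaldehyde | COc1cc(O[Si](C(C)C)(C(C)C)C(C)C)cc(O)c1C=O | intermediate
4 | [2-(2-formyl-3-methoxy-5-{[triisopropylsilyl]oxy}phenoxy)ethylidene]triphenylphosphorane (ylide) | COc1cc(O[Si](C(C)C)(C(C)C)C(C)C)cc(OC[CH-][P+](c2ccccc2)(c2ccccc2)c2ccccc2)c1C=O | intermediate (not isolated)
5 | 5-methoxy-7-[(triisopropylsilyl)oxy]-2H-chromene | COc1cc(O[Si](C(C)C)(C(C)C)C(C)C)cc2OCC=Cc12 | intermediate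
6 | 4-iodoresorcinol (4-iodobenzene-1,3-diol) | Oc1ccc(I)c(O)c1 | starting material
7 | 2-iodo-5-[(triisopropylsilyl)oxy]phenol | Oc1cc(O[Si](C(C)C)(C(C)C)C(C)C)ccc1I | intermediate
8 | {4-iodo-3-[(2-methylbut-3-yn-2-yl)oxy]phenoxy}triisopropylsilane | C#CC(C)(C)Oc1cc(O[Si](C(C)C)(C(C)C)C(C)C)ccc1I | intermediate
9 | 6-iodo-2-(3-methylbuta-1,2-dien-1-yl)-3-[(triisopropylsilyl)oxy]phenol | CC(C)=C=Cc1c(O)c(I)ccc1O[Si](C(C)C)(C(C)C)C(C)C | intermediate (not isolated)
10 | (6Z)-2-iodo-6-(3-methylbut-2-en-1-ylidene)-5-[(triisopropylsilyl)oxy]cyclohexa-2,4-dien-1-one | O=C1C(I)=CC=C(O[Si](C(C)C)(C(C)C)C(C)C)/C1=C/C=C(C)C | intermediate (not isolated)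
11 | 8-iodo-2,2-dimethyl-5-[(triisopropylsilyl)oxy]-2H-chromene | CC1(C)C=Cc2c(O[Si](C(C)C)(C(C)C)C(C)C)ccc(I)c2O1 | intermediate
12 | (3R)-3-{2,2-dimethyl-5-[(triisopropylsilyl)oxy]-2H-chromen-8-yl}-5-methoxy-7-[(triisopropylsilyl)oxy]chromane | COc1cc(O[Si](C(C)C)(C(C)C)C(C)C)cc2c1C[C@H](c1ccc(O[Si](C(C)C)(C(C)C)C(C)C)c3c1OC(C)(C)C=C3)CO2 | intermediate
13 | (3R)-3-(5-hydroxy-2,2-dimethyl-2H-chromen-8-yl)-5-methoxychroman-7-ol | COc1cc(O)cc2c1C[C@H](c1ccc(O)c3c1OC(C)(C)C=C3)CO2 | target

**Step count**

Total steps: 8. Longest linear sequence: 5 steps (1, 2, 3, 7, 8 or 4, 5, 6, 7, 8).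

**Steps most likely to fail**

1. Step 7 (Proposed new method). The aryl–palladium intermediate may be reduced to the arene before the alkene inserts, and the enantioface discrimination in the insertion may be weak. The fallback uses known chemistry, sets out from 5 and 7 and comes back at 12. The free hydroxyl ortho to iodine in 7 serves as an internal trap: Heck oxyarylation of 5 with 7 (Pd(OAc)2, PPh3, Ag2CO3, acetone, reflux) should give the racemic cis-fused (±)-cis-1-methoxy-3,9-bis[(triisopropylsilyl)oxy]pterocarpan F1, in which the same C3–aryl bond is formed and the dihydrofuran is a temporary ring. Hydrogenolysis of its benzylic C–O bond (H2, Pd/C, EtOAc–EtOH, rt) should open that ring to the racemic (±)-2-{5-methoxy-7-[(triisopropylsilyl)oxy]chroman-3-yl}-5-[(triisopropylsilyl)oxy]phenol F2. Preparative chromatography on a chiral stationary phase would separate the enantiomers and deliver 2-{(3R)-5-methoxy-7-[(triisopropylsilyl)oxy]chroman-3-yl}-5-[(triisopropylsilyl)oxy]phenol F3, whose configuration would have to be assigned independently. Etherification of its only free hydroxyl under the conditions of step 5 should give (3R)-5-methoxy-3-{2-[(2-methylbut-3-yn-2-yl)oxy]-4-[(triisopropylsilyl)oxy]phenyl}-7-[(triisopropylsilyl)oxy]chromane F4. Heating as in step 6 should close the pyran onto the only free ortho carbon and return to 12.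

2. Step 3. The oxa-Michael addition is reversible and the Wittig closure onto a hindered, electron-rich formyl group may be slow, so that silyl loss under the basic conditions competes. The fallback sets out from 3 and comes back at 5. O-Allylation (allyl bromide, K2CO3, acetone, reflux) should give 2-(allyloxy)-6-methoxy-4-[(triisopropylsilyl)oxy]benzaldehyde F5. Wittig methylenation (Ph3PCH3Br, KOtBu, THF, 0 °C) should give [3-(allyloxy)-5-methoxy-4-vinylphenoxy]triisopropylsilane F6. Ring-closing metathesis (Grubbs second-generation catalyst, CH2Cl2, 40 °C) should then close ring C to 5.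

3. Step 5. O-Alkylation of the hindered, iodine-flanked phenoxide may stall while the tertiary propargylic chloride eliminates to the enyne. The fallback sets out from 7 and comes back at 11, bypassing 8 and step 6. Direct chromene annulation of 7 with 3-methylbut-2-enal (ethylenediammonium diacetate cat., xylene, 140 °C) proceeds by ortho C-alkylation, dehydration and oxa-6π electrocyclisation at the only free carbon ortho to the hydroxyl, and should give 11 in one operation; no new isolated compound arises (entry F0).

**Further compounds**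

F1 | step 7 | (±)-cis-1-methoxy-3,9-bis[(triisopropylsilyl)oxy]pterocarpan (racemate; 6aR,11aR enantiomer drawn) | COc1cc(O[Si](C(C)C)(C(C)C)C(C)C)cc2OC[C@H]3c4ccc(O[Si](C(C)C)(C(C)C)C(C)C)cc4O[C@H]3c12
F2 | step 7 | (±)-2-{5-methoxy-7-[(triisopropylsilyl)oxy]chroman-3-yl}-5-[(triisopropylsilyl)oxy]phenol (racemate) | COc1cc(O[Si](C(C)C)(C(C)C)C(C)C)cc2c1CC(c1ccc(O[Si](C(C)C)(C(C)C)C(C)C)cc1O)CO2
F3 | step 7 | 2-{(3R)-5-methoxy-7-[(triisopropylsilyl)oxy]chroman-3-yl}-5-[(triisopropylsilyl)oxy]phenol | COc1cc(O[Si](C(C)C)(C(C)C)C(C)C)cc2c1C[C@H](c1ccc(O[Si](C(C)C)(C(C)C)C(C)C)cc1O)CO2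
F4 | step 7 | (3R)-5-methoxy-3-{2-[(2-methylbut-3-yn-2-yl)oxy]-4-[(triisopropylsilyl)oxy]phenyl}-7-[(triisopropylsilyl)oxy]chromane | COc1cc(O[Si](C(C)C)(C(C)C)C(C)C)cc2c1C[C@H](c1ccc(O[Si](C(C)C)(C(C)C)C(C)C)cc1OC(C)(C)C#C)CO2
F5 | step 3 | 2-(allyloxy)-6-methoxy-4-[(triisopropylsilyl)oxy]benzaldehyde | C=CCOc1cc(O[Si](C(C)C)(C(C)C)C(C)C)cc(OC)c1C=O
F6 | step 3 | [3-(allyloxy)-5-methoxy-4-vinylphenoxy]triisopropylsilane | C=CCOc1cc(O[Si](C(C)C)(C(C)C)C(C)C)cc(OC)c1C=C
F0 | step 5 | none | none
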